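**Retrosynthetic overview**
1. Target 18 ⇐ allyl-oxocane 14: ozonolysis, Z-selective Peterson enyne formation, desilylation.
2. Oxocane (formed last) ⇐ oxolane 11: the oxolane oxygen displaces a C6 triflate (C6–O bond), and chloride opens the resulting bicyclic oxonium at C9 (C9–Cl). This relay ring expansion is the key step and is new.
3. 11 ⇐ aldehyde 8: organocatalytic α-chlorination (C7) and allylboration (C6).
4. Oxolane ring B (formed first) ⇐ acetonide 5: ketal-participating bromoetherification of the 12E-olefin (C12–O, C13–Br).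
5. 5 ⇐ 2-deoxy-D-ribose 1 (C8–C12, stereocentres C9 and C10); propylidene by Julia–Kocienski olefination, C6–C7 by acetylide alkylation.

Assumption: carbons are labelled C1–C15 along the chain of the target (C1 = alkyne CH; ring O on C6 and C12; Cl on C7 and C9; OAc on C10; Br on C13), and all reagents named under Conditions, including the propyl tetrazolyl sulfone, are bought.

**Step 1**
Reactants: 1 2-deoxy-D-ribose
Product: 2 2-deoxy-3,4-O-isopropylidene-D-erythro-pentopyranose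
Conditions: 2-methoxypropene, PPTS (cat.), EtOAc, 0 °C to rt
Reagents that add atoms: 2-methoxypropene, COC(C)=C
Why: Acid-catalysed ketalisation takes the only cis-vicinal diol (O3/O4 of the pyranose form), leaving the lactol free and the two sugar stereocentres (later C10 and C9) untouched.

**Step 2**
Reactants: 2 2-deoxy-3,4-O-isopropylidene-D-erythro-pentopyranose
Product: 3 [(4R,5S)-2,2-dimethyl-5-[(2E)-pent-2-en-1-yl]-1,3-dioxolan-4-yl]methanol
Conditions: 1-phenyl-5-(propylsulfonyl)-1H-tetrazole, KN(SiMe3)2, DME, −60 °C to rt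
Reagents that add atoms: 1-phenyl-5-(propylsulfonyl)-1H-tetrazole, CCCS(=O)(=O)c1nnnn1-c1ccccc1
Why: Julia–Kocienski olefination on the open-chain hydroxy-aldehyde tautomer of the lactol; the phenyltetrazolyl sulfone with a potassium base in DME gives the E-olefin (C12=C13) and frees the primary C8 hydroxyl.

**Step 3**
Reactants: 3 [(4R,5S)-2,2-dimethyl-5-[(2E)-pent-2-en-1-yl]-1,3-dioxolan-4-yl]methanol
Product: 4 [(4R,5S)-2,2-dimethyl-5-[(2E)-pent-2-en-1-yl]-1,3-dioxolan-4-yl]methyl 4-methylbenzenesulfonate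
Conditions: TsCl, Et3N, DMAP (cat.), CH2Cl2, 0 °C to rt
Reagents that add atoms: p-toluenesulfonyl chloride, Cc1ccc(cc1)S(Cl)(=O)=O
Why: Routine sulfonylation of the only hydroxyl group.

**Step 4**
Reactants: 4 [(4R,5S)-2,2-dimethyl-5-[(2E)-pent-2-en-1-yl]-1,3-dioxolan-4-yl]methyl 4-methylbenzenesulfonate
Product: 5 (4S,5R)-2,2-dimethyl-4-[(2E)-pent-2-en-1-yl]-5-(prop-2-yn-1-yl)-1,3-dioxolane
Conditions: LiC≡CH·H2NCH2CH2NH2, DMSO, rt
Reagents that add atoms: lithium acetylide–ethylenediamine complex, [Li]C#C.NCCN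
Why: SN2 alkynylation of a primary tosylate installs C7 and C6 as a terminal alkyne, a masked aldehyde that is inert to the bromination that follows.

**Step 5**
Reactants: 5 (4S,5R)-2,2-dimethyl-4-[(2E)-pent-2-en-1-yl]-5-(prop-2-yn-1-yl)-1,3-dioxolane
Product: 7 (2R,3S,5R)-5-[(1S)-1-bromopropyl]-2-(prop-2-yn-1-yl)oxolan-3-yl acetate, via hydroxy-oxolane 6 (not isolated)
Conditions: NBS, MeCN, H2O (5 equiv), 0 °C, dark; work-up; then Ac2O, pyridine, DMAP (cat.), CH2Cl2, 0 °C to rt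
Reagents that add atoms: N-bromosuccinimide, O=C1CCC(=O)N1Br; acetic anhydride, CC(=O)OC(C)=O
Why: Ketal-participating 5-exo bromoetherification (the bromine analogue of the iodonium cyclisation of alkenyl isopropylidene acetals): the dioxolane oxygen on C9 opens the bromonium ion anti, so the E-olefin gives 12R,13S; in the bridged oxonium the bromopropyl group turns away from the CMe2 bridge, which makes the oxolane 2,5-cis; loss of acetone frees the C10 hydroxyl, which is acetylated.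

**Step 6**
Reactants: 7 (2R,3S,5R)-5-[(1S)-1-bromopropyl]-2-(prop-2-yn-1-yl)oxolan-3-yl acetate
Product: 8 (2R,3S,5R)-5-[(1S)-1-bromopropyl]-2-(3-oxopropyl)oxolan-3-yl acetate
Conditions: [CpRu(MeCN)3]PF6 (5 mol %), 5,5'-bis(trifluoromethyl)-2,2'-bipyridine (5 mol %), H2O, NMP, 50 °C
Reagents that add atoms: water, O
Why: Ruthenium-catalysed anti-Markovnikov hydration of the terminal alkyne (via a vinylidene) gives the C6 aldehyde under neutral conditions that spare the acetate and the secondary bromide.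

**Step 7**
Reactants: 8 (2R,3S,5R)-5-[(1S)-1-bromopropyl]-2-(3-oxopropyl)oxolan-3-yl acetate
Product: 11 (2R,3S,5R)-5-[(1S)-1-bromopropyl]-2-[(2S,3R)-2-chloro-3-hydroxyhex-5-en-1-yl]oxolan-3-yl acetate, via α-chloroaldehyde 9 (not isolated), via borinate ester 10 (not isolated)
Conditions: NCS, (2R,5R)-2,5-diphenylpyrrolidine (10 mol %), CH2Cl2, 0 °C to rt; pentane, filter, concentrate; then (+)-Ipc2B(allyl), Et2O, −78 °C; HOCH2CH2NH2, rt
Reagents that add atoms: N-chlorosuccinimide, O=C1CCC(=O)N1Cl; (+)-B-allyldiisopinocampheylborane, C=CCB([C@H]1C[C@H]2C[C@@H]([C@@H]1C)C2(C)C)[C@H]1C[C@H]2C[C@@H]([C@@H]1C)C2(C)C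
Why: Enamine-catalysed α-chlorination sets C7 as S under catalyst control (chlorine enters anti to the phenyl group flanking the enamine carbon), and Brown allylboration with the Re-face-selective (+)-reagent, matched with the Cornforth preference of the α-chloroaldehyde, sets C6 as R (anti chlorohydrin).

**Step 8**
Reactants: 11 (2R,3S,5R)-5-[(1S)-1-bromopropyl]-2-[(2S,3R)-2-chloro-3-hydroxyhex-5-en-1-yl]oxolan-3-yl acetate
Product: 14 (2R,4S,5S,7S,8S)-2-[(1S)-1-bromopropyl]-5,7-dichloro-8-(prop-2-en-1-yl)oxocan-4-yl acetate, via secondary triflate 12 (not isolated), via bicyclic oxonium triflate 13 (not isolated)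
Conditions: Tf2O, 2,6-di-tert-butyl-4-methylpyridine, CH2Cl2, −78 to −30 °C; then Bu4NCl, −78 to 0 °C
Reagents that add atoms: tetrabutylammonium chloride, CCCC[N+](CCCC)(CCCC)CCCC.[Cl-]
Why: Proposed new method: a sulfonate-triggered relay ring expansion of an oxolane to an oxocane terminated by external chloride; the oxolane oxygen displaces the C6 triflate (five-membered O-participation, inversion, 6R→6S, forming the C6–O bond of the target) to give the cis-fused 1-oxoniabicyclo[3.3.0]octane 13, and chloride then opens the ring-fusion C9–O bond by SN2 (inversion, giving 9S-Cl), merging the two five-membered rings into the oxocane; the argument for C9 is that its backside lies on the open convex edge next to the unsubstituted C8 methylene, whereas C6 is flanked by the C7 chloride and C12 by the inward-pointing CHBrEt branch, and only fusion-bond cleavage releases the strain of both rings, but this site selectivity is unproven and is the main uncertainty of the route; closest known chemistry: bromonium-initiated oxolane-to-oxocane expansions in which a tethered carbonyl opens the same kind of oxonium ion at the bridgehead, and sulfonate-triggered ring expansions of cyclic ethers through bicyclic oxonium ions.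

**Step 9**
Reactants: 14 (2R,4S,5S,7S,8S)-2-[(1S)-1-bromopropyl]-5,7-dichloro-8-(prop-2-en-1-yl)oxocan-4-yl acetate
Product: 16 (2R,4S,5S,7S,8S)-2-[(1S)-1-bromopropyl]-5,7-dichloro-8-(2-oxoethyl)oxocan-4-yl acetate, via ozonide 15 (not isolated)
Conditions: O3, CH2Cl2, −78 °C; then PPh3, −78 °C to rt
Reagents that add atoms: ozone, [O-][O+]=O
Why: Ozonolysis with reductive work-up cleaves the only olefin left in the molecule to the C4 aldehyde.

**Step 10**
Reactants: 16 (2R,4S,5S,7S,8S)-2-[(1S)-1-bromopropyl]-5,7-dichloro-8-(2-oxoethyl)oxocan-4-yl acetate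
Product: 17 (2R,4S,5S,7S,8S)-2-[(1S)-1-bromopropyl]-5,7-dichloro-8-[(2Z)-5-(triisopropylsilyl)pent-2-en-4-yn-1-yl]oxocan-4-yl acetate
Conditions: iPr3SiC≡CCH2SiiPr3, n-BuLi, THF, −20 °C; then 16, −78 °C
Reagents that add atoms: 1,3-bis(triisopropylsilyl)propyne, CC(C)[Si](C(C)C)(C(C)C)CC#C[Si](C(C)C)(C(C)C)C(C)C
Why: Peterson olefination with the lithiated bis-silylpropyne gives the Z-enyne (bulky silyl groups enforce the syn-elimination geometry); at −78 °C the aldehyde reacts far faster than the acetate.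

**Step 11**
Reactants: 17 (2R,4S,5S,7S,8S)-2-[(1S)-1-bromopropyl]-5,7-dichloro-8-[(2Z)-5-(triisopropylsilyl)pent-2-en-4-yn-1-yl]oxocan-4-yl acetate
Product: 18 (2R,4S,5S,7S,8S)-2-[(1S)-1-bromopropyl]-5,7-dichloro-8-[(2Z)-pent-2-en-4-yn-1-yl]oxocan-4-yl acetate
Conditions: Bu4NF, AcOH (1:1), THF, 0 °C to rt
Reagents that add atoms: none
Why: Buffered fluoride desilylation of the alkynylsilane leaves the acetate and the secondary halides intact and gives the target.

**Compound list**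
1 | 2-deoxy-D-ribose (drawn open-chain) | O=CC[C@H](O)[C@H](O)CO | starting material
2 | 2-deoxy-3,4-O-isopropylidene-D-erythro-pentopyranose (anomer mixture) | OC1C[C@@H]2OC(C)(C)O[C@@H]2CO1 | intermediate
3 | [(4R,5S)-2,2-dimethyl-5-[(2E)-pent-2-en-1-yl]-1,3-dioxolan-4-yl]methanol | CC/C=C/C[C@@H]1OC(C)(C)O[C@@H]1CO | intermediate
4 | [(4R,5S)-2,2-dimethyl-5-[(2E)-pent-2-en-1-yl]-1,3-dioxolan-4-yl]methyl 4-methylbenzenesulfonate | CC/C=C/C[C@@H]1OC(C)(C)O[C@@H]1COS(=O)(=O)c1ccc(C)cc1 | intermediate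
5 | (4S,5R)-2,2-dimethyl-4-[(2E)-pent-2-en-1-yl]-5-(prop-2-yn-1-yl)-1,3-dioxolane | CC/C=C/C[C@@H]1OC(C)(C)O[C@@H]1CC#C | intermediate
6 | (2R,3S,5R)-5-[(1S)-1-bromopropyl]-2-(prop-2-yn-1-yl)oxolan-3-ol | C#CC[C@H]1O[C@@H]([C@@H](Br)CC)C[C@@H]1O | intermediate
7 | (2R,3S,5R)-5-[(1S)-1-bromopropyl]-2-(prop-2-yn-1-yl)oxolan-3-yl acetate | C#CC[C@H]1O[C@@H]([C@@H](Br)CC)C[C@@H]1OC(C)=O | intermediate
8 | (2R,3S,5R)-5-[(1S)-1-bromopropyl]-2-(3-oxopropyl)oxolan-3-yl acetate | O=CCC[C@H]1O[C@@H]([C@@H](Br)CC)C[C@@H]1OC(C)=O | intermediate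
9 | (2R,3S,5R)-5-[(1S)-1-bromopropyl]-2-[(2S)-2-chloro-3-oxopropyl]oxolan-3-yl acetate | O=C[C@@H](Cl)C[C@H]1O[C@@H]([C@@H](Br)CC)C[C@@H]1OC(C)=O | intermediate
10 | O-diisopinocampheylborinate of 11 | C=CC[C@@H](OB([C@H]2C[C@H]3C[C@@H]([C@@H]2C)C3(C)C)[C@H]2C[C@H]3C[C@@H]([C@@H]2C)C3(C)C)[C@@H](Cl)C[C@H]1O[C@@H]([C@@H](Br)CC)C[C@@H]1OC(C)=O | intermediate
11 | (2R,3S,5R)-5-[(1S)-1-bromopropyl]-2-[(2S,3R)-2-chloro-3-hydroxyhex-5-en-1-yl]oxolan-3-yl acetate | C=CC[C@@H](O)[C@@H](Cl)C[C@H]1O[C@@H]([C@@H](Br)CC)C[C@@H]1OC(C)=O | intermediate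
12 | (2R,3S,5R)-5-[(1S)-1-bromopropyl]-2-[(2S,3R)-2-chloro-3-(trifluoromethanesulfonyloxy)hex-5-en-1-yl]oxolan-3-yl acetate | C=CC[C@@H](OS(=O)(=O)C(F)(F)F)[C@@H](Cl)C[C@H]1O[C@@H]([C@@H](Br)CC)C[C@@H]1OC(C)=O | intermediate
13 | (2S,3S,5R,6S,8R)-6-acetoxy-8-[(1S)-1-bromopropyl]-3-chloro-2-(prop-2-en-1-yl)-1-oxoniabicyclo[3.3.0]octane trifluoromethanesulfonate (O+ bonded to C6, C9 and C12) | C=CC[C@H]1[C@@H](Cl)C[C@@H]2[C@@H](OC(C)=O)C[C@H]([C@@H](Br)CC)[O+]12.[O-]S(=O)(=O)C(F)(F)F | intermediate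
14 | (2R,4S,5S,7S,8S)-2-[(1S)-1-bromopropyl]-5,7-dichloro-8-(prop-2-en-1-yl)oxocan-4-yl acetate | C=CC[C@@H]1O[C@@H]([C@@H](Br)CC)C[C@H](OC(C)=O)[C@@H](Cl)C[C@@H]1Cl | intermediate
15 | ozonide of 14 (1,2,4-trioxolan-3-ylmethyl on the oxocane) | C1OC(C[C@@H]2O[C@@H]([C@@H](Br)CC)C[C@H](OC(C)=O)[C@@H](Cl)C[C@@H]2Cl)OO1 | intermediate
16 | (2R,4S,5S,7S,8S)-2-[(1S)-1-bromopropyl]-5,7-dichloro-8-(2-oxoethyl)oxocan-4-yl acetate | O=CC[C@@H]1O[C@@H]([C@@H](Br)CC)C[C@H](OC(C)=O)[C@@H](Cl)C[C@@H]1Cl | intermediate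
17 | (2R,4S,5S,7S,8S)-2-[(1S)-1-bromopropyl]-5,7-dichloro-8-[(2Z)-5-(triisopropylsilyl)pent-2-en-4-yn-1-yl]oxocan-4-yl acetate | CC(C)[Si](C(C)C)(C(C)C)C#C/C=C\C[C@@H]1O[C@@H]([C@@H](Br)CC)C[C@H](OC(C)=O)[C@@H](Cl)C[C@@H]1Cl | intermediate
18 | (2R,4S,5S,7S,8S)-2-[(1S)-1-bromopropyl]-5,7-dichloro-8-[(2Z)-pent-2-en-4-yn-1-yl]oxocan-4-yl acetate | C#C/C=C\C[C@@H]1O[C@@H]([C@@H](Br)CC)C[C@H](OC(C)=O)[C@@H](Cl)C[C@@H]1Cl | target

**Totals and risks**
Total step count: 11. Longest linear sequence: 11 (fully linear).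

Steps most likely to fail:

1. Step 8 (the proposed new ring expansion). Chloride may attack oxonium 13 at C6 or C12 instead of C9, giving isomeric oxolanes, and the C10 acetate may intercept the ion.

2. Step 5 (bromoetherification). The risks are 6-endo closure, intermolecular bromohydrin formation and an insufficient 2,5-cis ratio. Fallback setting out from 5 and coming back at 6: remove the ketal with 80% aqueous AcOH at 40 °C to give (4R,5S,7E)-dec-7-en-1-yne-4,5-diol F3. Cyclise the free C9 hydroxyl with 2,4,4,6-tetrabromocyclohexa-2,5-dienone in anhydrous CH2Cl2 at −20 °C (hydroxyl-driven 5-exo bromoetherification, no ketal fragmentation and no water) to give 6, which is acetylated to 7 as in step 5. This removes the water-dependent failure modes but does not by itself guarantee a better cis ratio.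

3. Step 2 (olefination of a free lactol). The risks are low conversion and an E/Z ratio that would carry through as the C13 epimer. Fallback setting out from 2 and coming back at 3: homologate the lactol with dimethyl (1-diazo-2-oxopropyl)phosphonate, K2CO3, MeOH to [(4R,5S)-2,2-dimethyl-5-(prop-2-yn-1-yl)-1,3-dioxolan-4-yl]methanol F1. Treat with n-BuLi (2.1 equiv), THF/DMPU, then EtI to give [(4R,5S)-2,2-dimethyl-5-(pent-2-yn-1-yl)-1,3-dioxolan-4-yl]methanol F2. Dissolving-metal reduction (Na, NH3, t-BuOH, −33 °C) gives 3 as the pure E isomer.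

**Further compounds**
F1 | step 2 | [(4R,5S)-2,2-dimethyl-5-(prop-2-yn-1-yl)-1,3-dioxolan-4-yl]methanol | C#CC[C@@H]1OC(C)(C)O[C@@H]1CO
F2 | step 2 | [(4R,5S)-2,2-dimethyl-5-(pent-2-yn-1-yl)-1,3-dioxolan-4-yl]methanol | CCC#CC[C@@H]1OC(C)(C)O[C@@H]1CO
F3 | step 5 | (4R,5S,7E)-dec-7-en-1-yne-4,5-diol | CC/C=C/C[C@H](O)[C@H](O)CC#C
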